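**Remarks on the chemistry (assumptions, one line each)**

- Ring locants used in every name: O1, C2 (aryl), C3 (cinnamyl arm), C4, C5 (carbinol arm), C6; the exocyclic carbinol carbon is C7. These locants are kept even where a strictly systematic name would number the ring the other way.
- Abbreviations: TBS = tert-butyl(dimethyl)silyl, TIPS = tri(propan-2-yl)silyl, TES = triethylsilyl, Bn = benzyl, PT = 1-phenyl-1H-tetrazol-5-yl.
- CrCl(L*) is the chloride complex of trivalent chromium with L*, the doubly deprotonated Schiff base of (1R,2S)-1-amino-2-indanol and 3-(1-adamantyl)-2-hydroxy-5-methylbenzaldehyde. It is assumed, by analogy with other aldehydes, that this antipode sends the diene to the Re face of the aldehyde; if the sense is the opposite, the (1S,2R) ligand is used and nothing else changes.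
- Design of the precursor: the diene carries benzyl on the side-chain oxygen and TBS on the C2 hydroxymethyl arm, and the phenols are TIPS ethers. With the opposite pattern, hydrogenolysis would free the C5 arm first. The acid-labile, para-oxygenated C7 carbinol would then have to be made early, protected, and carried through an acidic desilylation and a second oxidation.

## Structural features

The target is a single oxane ring with three 4-hydroxyphenyl groups: one directly on C2, one at the end of an (E)-cinnamyl chain on C3 (C3–CH2–CH=CH–Ar), and one on the exocyclic secondary carbinol C7 attached to C5; C4 and C6 are methylenes. There are four stereocentres: C2 (R) and C3 (S) are adjacent, C5 (R) is 1,3 to C3, and C7 (R) is adjacent to C5. The three ring substituents are all cis, so no chair places all of them equatorial, and the arrangement has to be set kinetically. The fragile functions are the benzylic C2–O1 ether and the C7 hydroxyl, both para to a phenol oxygen and therefore open to quinone-methide ionisation, and the electron-rich styrene, which tolerates neither hydrogenation nor strong acid. The real difficulty is the cis C2/C3/C5 pattern together with C7 in one absolute configuration, while three chemically identical phenols are carried. The key step uses the fact that O1 and C2 with its aryl group are a 4-oxybenzaldehyde unit, and that C3–C4–C5–C6 with the arms on C3 and C5 are a four-carbon diene oxygenated at C4 and C6. The C4 oxygen is needed only for reactivity and is deleted afterwards, and that deletion leaves the alkene from which C5 is set.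

## Logic of the disconnections

26 to 25: the three aryl O–Si bonds are cut last. Free phenols para to C2–O1 and C7–O make both benzylic positions ionisable, so they should exist only in the final compound. The gain is that every earlier intermediate is a robust silyl ether. The forward step must remove three silyl groups with buffered fluoride, without acid or strong base.

25 to 21 and 24 (24 from 23, 23 from 22): the C7–aryl bond is cut. C7 is the only exocyclic stereocentre and O1 is β to the carbonyl, so a magnesium chelate can relay C5 to C7. The gain is the loss of one aryl ring and one stereocentre. The forward addition must be chelation-controlled and faster than enolisation at C5.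

21 to 20 to 19: no skeletal bond is cut; the C7 oxidation level is adjusted and the alkyl O–Si bond is cleaved. The C5 hydroxymethyl stays masked until the styrene is in place. The forward acid must remove an alkyl silyl ether and leave two aryl silyl ethers and the styrene.

19 to 18 and 11: the styrene C=C is cut. It is the one function that cannot pass through hydrogenation, so it is made after C5 is set. The gain is the loss of the second aryl ring, and 11 is also the dienophile of the key step. The forward olefination must be E-selective.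

18 to 17 to 16: the C–S bond is traced back to the primary C–O bond (substitution, then S-oxidation before any alkene is present). The gain is a simple primary alcohol. The forward steps must leave the silyl ethers alone.

16 to 15: the C4–H and C5–H bonds are removed and the benzyl C–O bond is restored. The gain is that C5 is traced to a ring alkene. The forward hydrogenation must occur on the face opposite the two cis groups and must spare the ring C2–O1 bond.

15 to 14 to 13: the C4–O bond is restored. The C4 carbonyl of 13 is indispensable for the cycloaddition but absent from the target. 1,2-Reduction and allylic hydride transposition remove it and leave C4=C5. The forward ionisation must occur at C4 and not at C2.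

13 to 9 and 11 (through 12): C2–C3 and O1–C6 are cut together. The gain is the ring, two stereocentres and one aryl group in a single step from an achiral diene. The forward step must be a concerted, endo, catalyst-controlled cycloaddition.

9 to 8: the enol O–Si bond is cut; the forward enolisation must give the Z enol silane. 8 to 5 and 7 (7 from 6): the acyl–alkyl C–C bond is cut; the forward addition must stop at the ketone. 5 to 4: the C–N bond. 4 to 2 (through 3): the bond to the future C6 and the O–CH3 bond are cut, which places the one-carbon unit unambiguously; the forward condensation must avoid β-elimination. 2 to 1 and 11 to 10: O–Si bonds.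

## Other disconnections considered

Alternative 1: The cut is the O1–C2 ring bond. In the forward direction Sc(OTf)3 binds the geminal diester of cyclopropane A2, and the C6 hydroxyl displaces the aryl-bearing cyclopropane carbon with inversion, closing the oxane and leaving a malonate on C3 in A1.
- In its favour: ring closure is stereospecific, so the cis C2/C3 relation is written into the cis cyclopropane, and the malonate is a flexible handle. C5 and C7 are fixed before the ring exists, so no hydrogenation is needed; on this point it is better than the chosen plan.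
- Against it here: A2 already holds four stereocentres, so the stereochemical work is moved into an open chain and a stereodefined cyclopropane, not reduced. The para-oxygenated aryl donor makes an open benzylic cation a likely competitor to the invertive path, which would cost the stereospecificity at C2. The same Lewis acid meets the ionisable C7 silyl ether. The malonate must then be cut down by dealkoxycarbonylation, reduction and olefination.
- Comparison: structurally both plans close the ring and fix C2 in one step (equal). Mechanistically this is substrate stereospecificity against catalyst control in a concerted cycloaddition; both are sound in principle, but this one is more exposed to the electron-rich aryl group. In step economy the chosen plan should be shorter, because its precursor is achiral and made in five steps.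

Alternative 2: The cuts are C2–C3 and C5–C7 together, because the C2/C3 pair and the C7/C5 pair are the same aryl-carbinol unit repeated about C4. In the forward direction bis-imide A4 is enolised at both ends (MgCl2, Et3N, Me3SiCl) and adds to two molecules of aldehyde A5 to give the twofold-symmetric anti,anti adduct A3; no ring is closed.
- In its favour: four stereocentres and two of the three aryl rings arrive in one operation. C7 comes from a reagent-controlled aldol and not from a substrate-controlled addition; on this point it is better than the chosen plan. The symmetry of A3 means that acyl transfer from either carbinol to the distal imide gives the same ring.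
- Against it here: the ring still has to be made, and the C6 acyl carbon must be reduced to a methylene next to two ionisable benzylic C–O bonds. The other acyl carbon must become the CH2 of the cinnamyl arm, which needs reduction and a C–C coupling with a styryl unit. The double addition must be selective at both ends, and aldol adducts of electron-rich aryl aldehydes are prone to retro-aldol cleavage.
- Comparison: structurally it sets more stereocentres per step (better) but forms the ring later (worse). Mechanistically it uses two stoichiometric auxiliaries where the chosen plan uses a catalyst. In step economy the front end is shorter and the back end longer, so the two are about equal overall.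

Alternative 3: The cut is O1–C6, with the ring traced back to a furan. In the forward direction N-bromosuccinimide with NaHCO3 in aqueous THF oxidises the furan of carbinol A7, and the opened enedione recloses through the carbinol oxygen to hemiacetal A6 (Achmatowicz rearrangement).
- In its favour: it is the shortest access to the oxygenated ring with the C2 aryl group. Only the carbinol stereocentre needs external control, and the C5 hydroxymethyl is already in place. It is the equal of the chosen plan in setting C5 by hydrogenation and better in the length of the ring synthesis.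
- Against it here: in A6 the C2–H is α to the ketone, benzylic and α to oxygen, so enolisation could erode the only stereocentre. The cinnamyl carbon must be attached at the C3 ketone by olefination of a hindered, enolisable ketone, and the C6 hydroxyl must be removed by ionic reduction. Hydrogenation must then set both C3 and C5 cis to the C2 aryl group in a substrate whose C2–O1 bond is both allylic and benzylic. The furyl aryl carbinol is acid-labile.
- Comparison: structurally the ring arrives sooner. Mechanistically C3 would rest on face selectivity of a heterogeneous hydrogenation, where the chosen plan uses a pericyclic transition state for C2/C3. It could be a few steps shorter, and so better in step economy, provided that selectivity holds.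

Key step: step 7

## Route

Step 1
Reactants: 1 methyl 3-hydroxypropanoate
Product: 2 methyl 3-(TBSO)propanoate
Conditions: TBSCl, imidazole, CH2Cl2, 0 °C → rt
Reagents that add atoms: tert-butyl(chloro)dimethylsilane, CC(C)(C)[Si](C)(C)Cl
Why: Imidazole-promoted silyl ether formation at the only hydroxyl; the ester is inert.

Step 2
Reactants: 2 methyl 3-(TBSO)propanoate
Product: 4 methyl (E)-2-(TBSO-methyl)-3-methoxyprop-2-enoate, via sodium formyl-ester enolate 3 (not isolated)
Conditions: NaH, HCO2Me, THF, 0 °C → rt; then Me2SO4, DMF, 0 °C → rt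
Reagents that add atoms: methyl formate, COC=O; dimethyl sulfate, COS(=O)(=O)OC
Why: Crossed Claisen condensation with the non-enolisable formate is driven by formation of the stabilised enolate 3 and is kept cold to limit E1cB loss of silanolate; dimethyl sulfate in DMF then O-methylates the hard enolate oxygen. The E isomer (methoxy anti to the ester) is the thermodynamically preferred enol ether, and any Z isomer is removed or equilibrated with a trace of acid.

Step 3
Reactants: 4 methyl (E)-2-(TBSO-methyl)-3-methoxyprop-2-enoate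
Product: 5 (E)-2-(TBSO-methyl)-N,3-dimethoxy-N-methylprop-2-enamide
Conditions: MeNH(OMe)·HCl, iPrMgCl, THF, −20 → 0 °C
Reagents that add atoms: N,O-dimethylhydroxylamine hydrochloride, CNOC.Cl
Why: Aminolysis of the ester by the chloromagnesium amide made in the flask (Weinreb amide synthesis); at low temperature acyl substitution is expected to outrun addition–elimination at the methoxy-bearing carbon, and the silyl ether and enol ether tolerate the basic medium.

Step 4
Reactants: 5 (E)-2-(TBSO-methyl)-N,3-dimethoxy-N-methylprop-2-enamide; 6 benzyl 3-bromopropyl ether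
Product: 8 (E)-6-(benzyloxy)-2-(TBSO-methyl)-1-methoxyhex-1-en-3-one, via 3-(benzyloxy)propylmagnesium bromide 7 (not isolated)
Conditions: 6, Mg, THF, rt; then 5, THF, −20 → 0 °C; aq NH4Cl
Reagents that add atoms: none
Why: Weinreb ketone synthesis: 7 adds once to give a magnesium-chelated tetrahedral adduct that collapses only on work-up, so no tertiary alcohol forms; the donor methoxy group deactivates the β-carbon toward conjugate attack.

Step 5
Reactants: 8 (E)-6-(benzyloxy)-2-(TBSO-methyl)-1-methoxyhex-1-en-3-one
Product: 9 (1E,3Z)-6-(benzyloxy)-2-(TBSO-methyl)-1-methoxy-3-(triethylsilyloxy)hexa-1,3-diene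
Conditions: Et3SiOTf, Et3N, Et2O, −78 → 0 °C
Reagents that add atoms: triethylsilyl trifluoromethanesulfonate, CC[Si](CC)(CC)OS(=O)(=O)C(F)(F)F
Why: Soft enolisation and O-silylation at the only enolisable α-carbon (silyl enol ether formation). The Z enol silane is favoured because the E isomer would press the C5 methylene against the C2 substituents (allylic 1,3-strain), and this places the chain on the outside of the s-cis diene.

Step 6
Reactants: 10 4-hydroxybenzaldehyde
Product: 11 4-(TIPSO)benzaldehyde
Conditions: iPr3SiCl, imidazole, DMF, rt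
Reagents that add atoms: chlorotri(propan-2-yl)silane, CC(C)[Si](Cl)(C(C)C)C(C)C
Why: Phenol silylation; the bulky TIPS ether should resist the basic and mildly acidic steps ahead and still fall to fluoride at the end.

Step 7
Reactants: 9 (1E,3Z)-6-(benzyloxy)-2-(TBSO-methyl)-1-methoxy-3-(triethylsilyloxy)hexa-1,3-diene; 11 4-(TIPSO)benzaldehyde
Product: 13 (2R,3R)-3-[2-(benzyloxy)ethyl]-5-(TBSO-methyl)-2-[4-(TIPSO)phenyl]-2,3-dihydro-4H-pyran-4-one, via silyl enol ether cycloadduct 12 (not isolated)
Conditions: CrCl(L*) (10 mol %), 4 Å sieves, EtOAc (minimal), rt; then CF3CO2H (cat.), CH2Cl2, 0 °C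
Reagents that add atoms: none
Why: The Lewis-acidic trivalent chromium centre of CrCl(L*) binds the carbonyl oxygen of 11, and 9 adds in a concerted, asynchronous [4+2] cycloaddition: the enol-silane carbon bonds to the carbonyl carbon (new C2–C3) and the carbonyl oxygen bonds to the methoxy-bearing terminus (new O1–C6). The closest known reaction type is the chromium Schiff-base catalysed hetero-Diels–Alder reaction of aldehydes with 1-alkoxy-3-silyloxy dienes, which gives cis-2,3-disubstituted dihydropyranones. The one ring is closed by the cycloaddition itself, both ring bonds forming in a single suprafacial event, so 12 forms directly; trifluoroacetic acid then expels methanol and the triethylsilyl group to give the vinylogous ester 13. C2 is controlled by the catalyst, which is taken to expose the Re face of the bound aldehyde. C3 is controlled by the diene geometry and the endo rule: the (3Z) enol silane holds its CH2 chain outside the s-cis diene and the aryl group lies endo, so aryl and chain end cis. The step needs endo selectivity and a concerted path in place of a stepwise Mukaiyama aldol; the mild chromium chloride complex without protic or strongly Lewis-acidic additives and the (1E,3Z) geometry should secure both. The acid treatment is brief and cold so that the now enolisable C3 does not epimerise.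

Step 8
Reactants: 13 (2R,3R)-3-[2-(benzyloxy)ethyl]-5-(TBSO-methyl)-2-[4-(TIPSO)phenyl]-2,3-dihydro-4H-pyran-4-one
Product: 14 (2R,3S,4R)-3-[2-(benzyloxy)ethyl]-5-(TBSO-methyl)-2-[4-(TIPSO)phenyl]-3,4-dihydro-2H-pyran-4-ol
Conditions: NaBH4, CeCl3·7H2O, MeOH, −78 → −40 °C
Reagents that add atoms: none
Why: Luche reduction: cerium-activated borohydride adds 1,2 to the vinylogous ester carbonyl, with hydride expected anti to the pseudo-axial C3 chain. The C4 configuration is of no consequence because C4 loses its oxygen in step 9, and the cold, near-neutral medium should leave C3 and the aryl silyl ether untouched.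

Step 9
Reactants: 14 (2R,3S,4R)-3-[2-(benzyloxy)ethyl]-5-(TBSO-methyl)-2-[4-(TIPSO)phenyl]-3,4-dihydro-2H-pyran-4-ol
Product: 15 (2R,3S)-3-[2-(benzyloxy)ethyl]-5-(TBSO-methyl)-2-[4-(TIPSO)phenyl]-3,6-dihydro-2H-pyran
Conditions: Et3SiH, BF3·OEt2, CH2Cl2, −78 °C
Reagents that add atoms: none
Why: Ferrier-type ionisation of the allylic hydroxyl gives the O1-stabilised allyl cation, which takes hydride from Et3SiH at C6, the carbon next to oxygen, so the double bond moves to C4=C5 (reductive allylic transposition). At −78 °C the silyl ethers and the C2–O1 bond, which cannot ionise while O1 carries the positive charge, should survive.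

Step 10
Reactants: 15 (2R,3S)-3-[2-(benzyloxy)ethyl]-5-(TBSO-methyl)-2-[4-(TIPSO)phenyl]-3,6-dihydro-2H-pyran
Product: 16 2-[(2R,3R,5R)-5-(TBSO-methyl)-2-[4-(TIPSO)phenyl]oxan-3-yl]ethanol
Conditions: H2 (1 atm), 10% Pd/C, EtOAc, rt
Reagents that add atoms: none
Why: Heterogeneous hydrogenation: the C2 aryl group and the C3 chain lie on one face of the half-chair, so hydrogen is delivered to the other face of C4=C5 and the C5 substituent ends cis to both (C5 set). The unhindered primary benzyl ether is hydrogenolysed in the same operation, and this is expected to be much faster than cleavage of the hindered secondary ring C2–O1 bond.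

Step 11
Reactants: 16 2-[(2R,3R,5R)-5-(TBSO-methyl)-2-[4-(TIPSO)phenyl]oxan-3-yl]ethanol
Product: 17 5-({2-[(2R,3R,5R)-5-(TBSO-methyl)-2-[4-(TIPSO)phenyl]oxan-3-yl]ethyl}sulfanyl)-1-phenyl-1H-tetrazole
Conditions: 1-phenyl-1H-tetrazole-5-thiol, PPh3, iPrO2CN=NCO2iPr, THF, 0 °C → rt
Reagents that add atoms: 1-phenyl-1H-tetrazole-5-thiol, Sc1nnnn1-c1ccccc1
Why: Mitsunobu thioetherification of the only free, primary alcohol with the acidic thiol; no stereocentre is involved.

Step 12
Reactants: 17 5-({2-[(2R,3R,5R)-5-(TBSO-methyl)-2-[4-(TIPSO)phenyl]oxan-3-yl]ethyl}sulfanyl)-1-phenyl-1H-tetrazole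
Product: 18 5-({2-[(2R,3R,5R)-5-(TBSO-methyl)-2-[4-(TIPSO)phenyl]oxan-3-yl]ethyl}sulfonyl)-1-phenyl-1H-tetrazole
Conditions: mCPBA, CH2Cl2, 0 °C → rt
Reagents that add atoms: 3-chloroperoxybenzoic acid, OOC(=O)c1cccc(Cl)c1
Why: Peracid oxidation of the sulfide through the sulfoxide to the sulfone; it is placed before any alkene exists, and aryl silyl ethers and the ring ether are not oxidised under these conditions.

Step 13
Reactants: 18 5-({2-[(2R,3R,5R)-5-(TBSO-methyl)-2-[4-(TIPSO)phenyl]oxan-3-yl]ethyl}sulfonyl)-1-phenyl-1H-tetrazole; 11 4-(TIPSO)benzaldehyde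
Product: 19 (2R,3S,5R)-5-(TBSO-methyl)-2-[4-(TIPSO)phenyl]-3-{(2E)-3-[4-(TIPSO)phenyl]prop-2-en-1-yl}oxane
Conditions: KN(SiMe3)2 added to 18 + 11, DME, −78 °C → rt
Reagents that add atoms: none
Why: Julia–Kocienski olefination: the sulfonyl carbanion adds to the non-enolisable aldehyde, and Smiles rearrangement with loss of SO2 and the tetrazolate gives the alkene. With an aryl aldehyde the elimination passes through a benzylic-stabilised intermediate that leads to the E alkene, and adding base to the mixture of both partners suppresses self-condensation of the sulfone.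

Step 14
Reactants: 19 (2R,3S,5R)-5-(TBSO-methyl)-2-[4-(TIPSO)phenyl]-3-{(2E)-3-[4-(TIPSO)phenyl]prop-2-en-1-yl}oxane
Product: 20 [(2R,3S,5S)-2-[4-(TIPSO)phenyl]-3-{(2E)-3-[4-(TIPSO)phenyl]prop-2-en-1-yl}oxan-5-yl]methanol
Conditions: PPTS (cat.), MeOH/CH2Cl2, rt
Reagents that add atoms: none
Why: Acid-catalysed methanolysis of a silyl ether: a primary alkyl TBS ether is cleaved far faster than aryl TIPS ethers, and pyridinium tosylate is too weak to ionise the C2–O1 bond or protonate the styrene.

Step 15
Reactants: 20 [(2R,3S,5S)-2-[4-(TIPSO)phenyl]-3-{(2E)-3-[4-(TIPSO)phenyl]prop-2-en-1-yl}oxan-5-yl]methanol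
Product: 21 (2R,3S,5R)-2-[4-(TIPSO)phenyl]-3-{(2E)-3-[4-(TIPSO)phenyl]prop-2-en-1-yl}oxane-5-carbaldehyde
Conditions: Dess–Martin periodinane, pyridine, CH2Cl2, 0 °C → rt
Reagents that add atoms: none
Why: Dess–Martin oxidation of the primary alcohol under buffered, non-basic conditions; the aldehyde, whose α-carbon C5 could epimerise, is used at once without chromatography.

Step 16
Reactants: 22 4-bromophenol
Product: 23 (4-bromophenoxy)tri(propan-2-yl)silane
Conditions: iPr3SiCl, imidazole, DMF, rt
Reagents that add atoms: chlorotri(propan-2-yl)silane, CC(C)[Si](Cl)(C(C)C)C(C)C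
Why: Phenol silylation as in step 6; it gives the precursor of the aryl nucleophile with the same phenol protection as the other two rings.

Step 17
Reactants: 21 (2R,3S,5R)-2-[4-(TIPSO)phenyl]-3-{(2E)-3-[4-(TIPSO)phenyl]prop-2-en-1-yl}oxane-5-carbaldehyde; 23 (4-bromophenoxy)tri(propan-2-yl)silane
Product: 25 (R)-[(2R,3S,5R)-2-[4-(TIPSO)phenyl]-3-{(2E)-3-[4-(TIPSO)phenyl]prop-2-en-1-yl}oxan-5-yl][4-(TIPSO)phenyl]methanol, via 4-(TIPSO)phenylmagnesium bromide 24 (not isolated)
Conditions: 23, Mg, THF, 40 °C; then 21, MgBr2·OEt2, CH2Cl2, −78 °C; aq NH4Cl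
Reagents that add atoms: none
Why: Grignard addition under chelation control: magnesium bridges the aldehyde oxygen and the ring oxygen O1, which is β to the carbonyl, in a six-membered chelate that needs the formyl group axial. The aryl group then adds to the carbonyl face anti to C4, which gives the 7R carbinol (hydroxyl anti to C4 along the Ar–C7–C5–C6 chain). The low temperature and the weakly basic aryl reagent limit enolisation at C5.

Step 18
Reactants: 25 (R)-[(2R,3S,5R)-2-[4-(TIPSO)phenyl]-3-{(2E)-3-[4-(TIPSO)phenyl]prop-2-en-1-yl}oxan-5-yl][4-(TIPSO)phenyl]methanol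
Product: 26 4-[(2R,3S,5R)-5-[(R)-hydroxy(4-hydroxyphenyl)methyl]-3-[(2E)-3-(4-hydroxyphenyl)prop-2-en-1-yl]oxan-2-yl]phenol
Conditions: Bu4NF, AcOH, THF, 0 °C
Reagents that add atoms: none
Why: Fluoride-mediated cleavage of the three aryl silyl ethers; acetic acid buffers the phenoxides so that quinone-methide formation at C2 or C7 and epimerisation at C2 are not triggered, and the C7 hydroxyl was never protected.

## Compound list

1 | methyl 3-hydroxypropanoate | COC(=O)CCO | starting material
2 | methyl 3-(TBSO)propanoate | COC(=O)CCO[Si](C)(C)C(C)(C)C | intermediate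
3 | sodium enolate of methyl 2-formyl-3-(TBSO)propanoate (delocalised, geometry not fixed; not isolated) | [Na+].[O-]C=C(CO[Si](C)(C)C(C)(C)C)C(=O)OC | intermediate
4 | methyl (E)-2-(TBSO-methyl)-3-methoxyprop-2-enoate | CO/C=C(CO[Si](C)(C)C(C)(C)C)/C(=O)OC | intermediate
5 | (E)-2-(TBSO-methyl)-N,3-dimethoxy-N-methylprop-2-enamide | CO/C=C(CO[Si](C)(C)C(C)(C)C)/C(=O)N(C)OC | intermediate
6 | benzyl 3-bromopropyl ether | BrCCCOCc1ccccc1 | starting material
7 | 3-(benzyloxy)propylmagnesium bromide (not isolated) | Br[Mg]CCCOCc1ccccc1 | intermediate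
8 | (E)-6-(benzyloxy)-2-(TBSO-methyl)-1-methoxyhex-1-en-3-one | CO/C=C(CO[Si](C)(C)C(C)(C)C)/C(=O)CCCOCc1ccccc1 | intermediate
9 | (1E,3Z)-6-(benzyloxy)-2-(TBSO-methyl)-1-methoxy-3-(triethylsilyloxy)hexa-1,3-diene | CO/C=C(CO[Si](C)(C)C(C)(C)C)/C(O[Si](CC)(CC)CC)=C/CCOCc1ccccc1 | intermediate
10 | 4-hydroxybenzaldehyde | O=Cc1ccc(O)cc1 | starting material
11 | 4-(TIPSO)benzaldehyde | O=Cc1ccc(O[Si](C(C)C)(C(C)C)C(C)C)cc1 | intermediate
12 | (2R,3R,6S)-3-[2-(benzyloxy)ethyl]-5-(TBSO-methyl)-6-methoxy-4-(triethylsilyloxy)-2-[4-(TIPSO)phenyl]-3,6-dihydro-2H-pyran (not isolated) | c1ccccc1COCC[C@H]2C(O[Si](CC)(CC)CC)=C(CO[Si](C)(C)C(C)(C)C)[C@@H](OC)O[C@H]2c3ccc(O[Si](C(C)C)(C(C)C)C(C)C)cc3 | intermediate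
13 | (2R,3R)-3-[2-(benzyloxy)ethyl]-5-(TBSO-methyl)-2-[4-(TIPSO)phenyl]-2,3-dihydro-4H-pyran-4-one | c1ccccc1COCC[C@H]2C(=O)C(CO[Si](C)(C)C(C)(C)C)=CO[C@H]2c3ccc(O[Si](C(C)C)(C(C)C)C(C)C)cc3 | intermediate
14 | (2R,3S,4R)-3-[2-(benzyloxy)ethyl]-5-(TBSO-methyl)-2-[4-(TIPSO)phenyl]-3,4-dihydro-2H-pyran-4-ol | c1ccccc1COCC[C@H]2[C@@H](O)C(CO[Si](C)(C)C(C)(C)C)=CO[C@H]2c3ccc(O[Si](C(C)C)(C(C)C)C(C)C)cc3 | intermediate
15 | (2R,3S)-3-[2-(benzyloxy)ethyl]-5-(TBSO-methyl)-2-[4-(TIPSO)phenyl]-3,6-dihydro-2H-pyran | c1ccccc1COCC[C@H]2C=C(CO[Si](C)(C)C(C)(C)C)CO[C@H]2c3ccc(O[Si](C(C)C)(C(C)C)C(C)C)cc3 | intermediate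
16 | 2-[(2R,3R,5R)-5-(TBSO-methyl)-2-[4-(TIPSO)phenyl]oxan-3-yl]ethanol | OCC[C@H]1C[C@@H](CO[Si](C)(C)C(C)(C)C)CO[C@H]1c2ccc(O[Si](C(C)C)(C(C)C)C(C)C)cc2 | intermediate
17 | 5-({2-[(2R,3R,5R)-5-(TBSO-methyl)-2-[4-(TIPSO)phenyl]oxan-3-yl]ethyl}sulfanyl)-1-phenyl-1H-tetrazole | c1ccccc1-n2nnnc2SCC[C@H]3C[C@@H](CO[Si](C)(C)C(C)(C)C)CO[C@H]3c4ccc(O[Si](C(C)C)(C(C)C)C(C)C)cc4 | intermediate
18 | 5-({2-[(2R,3R,5R)-5-(TBSO-methyl)-2-[4-(TIPSO)phenyl]oxan-3-yl]ethyl}sulfonyl)-1-phenyl-1H-tetrazole | c1ccccc1-n2nnnc2S(=O)(=O)CC[C@H]3C[C@@H](CO[Si](C)(C)C(C)(C)C)CO[C@H]3c4ccc(O[Si](C(C)C)(C(C)C)C(C)C)cc4 | intermediate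
19 | (2R,3S,5R)-5-(TBSO-methyl)-2-[4-(TIPSO)phenyl]-3-{(2E)-3-[4-(TIPSO)phenyl]prop-2-en-1-yl}oxane | CC(C)[Si](C(C)C)(C(C)C)Oc1ccc(/C=C/C[C@H]2C[C@@H](CO[Si](C)(C)C(C)(C)C)CO[C@H]2c3ccc(O[Si](C(C)C)(C(C)C)C(C)C)cc3)cc1 | intermediate
20 | [(2R,3S,5S)-2-[4-(TIPSO)phenyl]-3-{(2E)-3-[4-(TIPSO)phenyl]prop-2-en-1-yl}oxan-5-yl]methanol | CC(C)[Si](C(C)C)(C(C)C)Oc1ccc(/C=C/C[C@H]2C[C@@H](CO)CO[C@H]2c3ccc(O[Si](C(C)C)(C(C)C)C(C)C)cc3)cc1 | intermediate
21 | (2R,3S,5R)-2-[4-(TIPSO)phenyl]-3-{(2E)-3-[4-(TIPSO)phenyl]prop-2-en-1-yl}oxane-5-carbaldehyde | CC(C)[Si](C(C)C)(C(C)C)Oc1ccc(/C=C/C[C@H]2C[C@@H](C=O)CO[C@H]2c3ccc(O[Si](C(C)C)(C(C)C)C(C)C)cc3)cc1 | intermediate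
22 | 4-bromophenol | Oc1ccc(Br)cc1 | starting material
23 | (4-bromophenoxy)tri(propan-2-yl)silane | CC(C)[Si](C(C)C)(C(C)C)Oc1ccc(Br)cc1 | intermediate
24 | 4-(TIPSO)phenylmagnesium bromide (not isolated) | CC(C)[Si](C(C)C)(C(C)C)Oc1ccc([Mg]Br)cc1 | intermediate
25 | (R)-[(2R,3S,5R)-2-[4-(TIPSO)phenyl]-3-{(2E)-3-[4-(TIPSO)phenyl]prop-2-en-1-yl}oxan-5-yl][4-(TIPSO)phenyl]methanol | CC(C)[Si](C(C)C)(C(C)C)Oc1ccc(/C=C/C[C@H]2C[C@@H]([C@@H](O)c3ccc(O[Si](C(C)C)(C(C)C)C(C)C)cc3)CO[C@H]2c4ccc(O[Si](C(C)C)(C(C)C)C(C)C)cc4)cc1 | intermediate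
26 | 4-[(2R,3S,5R)-5-[(R)-hydroxy(4-hydroxyphenyl)methyl]-3-[(2E)-3-(4-hydroxyphenyl)prop-2-en-1-yl]oxan-2-yl]phenol | Oc1ccc(/C=C/C[C@H]2C[C@@H]([C@@H](O)c3ccc(O)cc3)CO[C@H]2c2ccc(O)cc2)cc1 | target

## Step count and least certain steps

Total: 18 steps. Longest linear sequence: 16 steps (1 to 26 through steps 1–5, 7–15, 17 and 18); steps 6 and 16 are side branches.

Step 7 (key step). The most likely failure is a slow cycloaddition, because the para-silyloxy aldehyde is a weak electrophile and the diene is fully substituted. Hydrolysis of the diene could then compete, and a partly stepwise aldol path could erode both the cis relation and the facial selectivity. Epimerisation at C3 during the acid treatment is a second hazard. The fallback sets out from 8 and 11 and returns at 13. Ketone 8 is converted into its Z enol borinate with Ipc2BOTf and iPr2NEt (CH2Cl2, −78 °C), using the antipode of the reagent that attacks the Re face of the aldehyde. A reagent-controlled syn aldol addition to 11 then gives (1E,4R,5R)-4-[2-(benzyloxy)ethyl]-2-(TBSO-methyl)-5-hydroxy-1-methoxy-5-[4-(TIPSO)phenyl]pent-1-en-3-one F1. Brief treatment with CF3CO2H in CH2Cl2 lets the hydroxyl add to the methoxy enone and expel methanol, which closes the ring to 13 with the syn aldol relation becoming cis C2/C3.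

Step 2. The ester enolate could lose silanolate by E1cB elimination before it is formylated, and some C-methylation could accompany O-methylation. The fallback sets out from 2 and returns at 4. Enolisation with LiN(iPr)2 in the presence of Me3SiCl (THF, −78 °C), so that the enolate is trapped as it forms, gives the ketene acetal 1-methoxy-1-(trimethylsilyloxy)-3-(TBSO)prop-1-ene F2. A Mukaiyama-type condensation with trimethyl orthoformate and catalytic Me3SiOTf gives racemic methyl 2-(TBSO-methyl)-3,3-dimethoxypropanoate F3. Elimination of methanol (Me3SiOTf, iPr2NEt, CH2Cl2, 0 °C) then gives 4.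

Step 9. The Lewis acid could ionise the benzylic C2–O1 bond of the product or strip silyl groups, and some hydride delivery at C4 is possible. The fallback sets out from 14 and returns at 15 without any Lewis acid. Mitsunobu coupling of 14 with 2-nitrobenzenesulfonyl hydrazide (PPh3, EtO2CN=NCO2Et, THF, −30 °C) gives N-[(2R,3S,4S)-3-[2-(benzyloxy)ethyl]-5-(TBSO-methyl)-2-[4-(TIPSO)phenyl]-3,4-dihydro-2H-pyran-4-yl]-2-nitrobenzenesulfonohydrazide F4. On warming this loses the sulfinic acid to give the allylic diazene (2R,3S,4S)-3-[2-(benzyloxy)ethyl]-5-(TBSO-methyl)-4-diazenyl-2-[4-(TIPSO)phenyl]-3,4-dihydro-2H-pyran F5. A retro-ene loss of N2 then delivers hydrogen to C6 and moves the double bond to C4=C5, giving 15. If substitution occurred with allylic shift, the enol ether isomer of 15 would result, and it would converge on 16 in step 10.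

Step 10. Hydrogenolysis of an allylic C–O bond or of the ring benzylic C2–O1 bond could compete while the alkene is still present, and face selectivity could be incomplete. The fallback sets out from 15 and returns at 16 by separating the two events. Saturation over PtO2 (H2, 1 atm, EtOAc), which is not expected to cleave C–O bonds under neutral conditions, gives (2R,3R,5R)-3-[2-(benzyloxy)ethyl]-5-(TBSO-methyl)-2-[4-(TIPSO)phenyl]oxane F6. The benzyl ether is then removed on this saturated compound, which has no allylic C–O bond left, by hydrogenolysis over Pd(OH)2/C (H2, EtOAc) stopped at the consumption of F6, giving 16.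

Step 17. Facial selectivity could be poor if chelation does not dominate, because the chelating chair carries the C3 and C5 groups 1,3-diaxial, and enolisation could epimerise C5. The fallback sets out from 21 and returns at 25, and it moves control from the substrate to a reagent. Addition of 24 in THF without regard to selectivity gives 25 mixed with its epimer (S)-[(2R,3S,5R)-2-[4-(TIPSO)phenyl]-3-{(2E)-3-[4-(TIPSO)phenyl]prop-2-en-1-yl}oxan-5-yl][4-(TIPSO)phenyl]methanol F7. Dess–Martin oxidation of the mixture gives [(2R,3S,5R)-2-[4-(TIPSO)phenyl]-3-{(2E)-3-[4-(TIPSO)phenyl]prop-2-en-1-yl}oxan-5-yl][4-(TIPSO)phenyl]methanone F8. Corey–Bakshi–Shibata reduction of F8 with 2-methyl-CBS-oxazaborolidine (the antipode that sets C7 as required) and catecholborane (toluene, −78 °C) is then expected to give the 7R alcohol 25, with the aryl group acting as the larger substituent; catecholborane is chosen because it should not hydroborate the styrene.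

## Further compounds

F1 | step 7 | (1E,4R,5R)-4-[2-(benzyloxy)ethyl]-2-(TBSO-methyl)-5-hydroxy-1-methoxy-5-[4-(TIPSO)phenyl]pent-1-en-3-one | CO/C=C(CO[Si](C)(C)C(C)(C)C)/C(=O)[C@H](CCOCc1ccccc1)[C@@H](O)c1ccc(O[Si](C(C)C)(C(C)C)C(C)C)cc1
F2 | step 2 | 1-methoxy-1-(trimethylsilyloxy)-3-(TBSO)prop-1-ene (mixture of geometric isomers) | COC(O[Si](C)(C)C)=CCO[Si](C)(C)C(C)(C)C
F3 | step 2 | methyl 2-(TBSO-methyl)-3,3-dimethoxypropanoate (racemic) | COC(OC)C(CO[Si](C)(C)C(C)(C)C)C(=O)OC
F4 | step 9 | N-[(2R,3S,4S)-3-[2-(benzyloxy)ethyl]-5-(TBSO-methyl)-2-[4-(TIPSO)phenyl]-3,4-dihydro-2H-pyran-4-yl]-2-nitrobenzenesulfonohydrazide | c1ccccc1COCC[C@H]2[C@H](N(N)S(=O)(=O)c4ccccc4[N+](=O)[O-])C(CO[Si](C)(C)C(C)(C)C)=CO[C@H]2c3ccc(O[Si](C(C)C)(C(C)C)C(C)C)cc3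
F5 | step 9 | (2R,3S,4S)-3-[2-(benzyloxy)ethyl]-5-(TBSO-methyl)-4-diazenyl-2-[4-(TIPSO)phenyl]-3,4-dihydro-2H-pyran | c1ccccc1COCC[C@H]2[C@H](N=N)C(CO[Si](C)(C)C(C)(C)C)=CO[C@H]2c3ccc(O[Si](C(C)C)(C(C)C)C(C)C)cc3
F6 | step 10 | (2R,3R,5R)-3-[2-(benzyloxy)ethyl]-5-(TBSO-methyl)-2-[4-(TIPSO)phenyl]oxane | c1ccccc1COCC[C@H]2C[C@@H](CO[Si](C)(C)C(C)(C)C)CO[C@H]2c3ccc(O[Si](C(C)C)(C(C)C)C(C)C)cc3
F7 | step 17 | (S)-[(2R,3S,5R)-2-[4-(TIPSO)phenyl]-3-{(2E)-3-[4-(TIPSO)phenyl]prop-2-en-1-yl}oxan-5-yl][4-(TIPSO)phenyl]methanol | CC(C)[Si](C(C)C)(C(C)C)Oc1ccc(/C=C/C[C@H]2C[C@@H]([C@H](O)c3ccc(O[Si](C(C)C)(C(C)C)C(C)C)cc3)CO[C@H]2c4ccc(O[Si](C(C)C)(C(C)C)C(C)C)cc4)cc1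
F8 | step 17 | [(2R,3S,5R)-2-[4-(TIPSO)phenyl]-3-{(2E)-3-[4-(TIPSO)phenyl]prop-2-en-1-yl}oxan-5-yl][4-(TIPSO)phenyl]methanone | CC(C)[Si](C(C)C)(C(C)C)Oc1ccc(/C=C/C[C@H]2C[C@@H](C(=O)c3ccc(O[Si](C(C)C)(C(C)C)C(C)C)cc3)CO[C@H]2c4ccc(O[Si](C(C)C)(C(C)C)C(C)C)cc4)cc1
A1 | alternative 1 | dimethyl 2-[(2R,3R,5R)-5-[(R)-(TBSO)(4-TBSO-phenyl)methyl]-2-(4-TBSO-phenyl)oxan-3-yl]propanedioate | COC(=O)C(C(=O)OC)[C@H]1C[C@@H]([C@@H](O[Si](C)(C)C(C)(C)C)c2ccc(O[Si](C)(C)C(C)(C)C)cc2)CO[C@H]1c1ccc(O[Si](C)(C)C(C)(C)C)cc1
A2 | alternative 1 | dimethyl (2S,3S)-2-[(2R,3R)-2-(hydroxymethyl)-3-(TBSO)-3-(4-TBSO-phenyl)propyl]-3-(4-TBSO-phenyl)cyclopropane-1,1-dicarboxylate | COC(=O)C1(C(=O)OC)[C@@H](C[C@H](CO)[C@@H](O[Si](C)(C)C(C)(C)C)c2ccc(O[Si](C)(C)C(C)(C)C)cc2)[C@H]1c1ccc(O[Si](C)(C)C(C)(C)C)cc1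
A3 | alternative 2 | (2S,4S)-1,5-bis[(4R)-4-benzyl-2-oxo-1,3-oxazolidin-3-yl]-2,4-bis[(R)-hydroxy(4-TBSO-phenyl)methyl]pentane-1,5-dione | O=C(N1[C@H](Cc2ccccc2)COC1=O)[C@H]([C@@H](O)c1ccc(O[Si](C)(C)C(C)(C)C)cc1)C[C@@H]([C@@H](O)c1ccc(O[Si](C)(C)C(C)(C)C)cc1)C(=O)N1[C@H](Cc2ccccc2)COC1=O
A4 | alternative 2 | 1,5-bis[(4R)-4-benzyl-2-oxo-1,3-oxazolidin-3-yl]pentane-1,5-dione | O=C(CCCC(=O)N1[C@H](Cc2ccccc2)COC1=O)N1[C@H](Cc2ccccc2)COC1=O
A5 | alternative 2 | 4-(TBSO)benzaldehyde | O=Cc1ccc(O[Si](C)(C)C(C)(C)C)cc1
A6 | alternative 3 | (2S)-6-hydroxy-2-(4-TBSO-phenyl)-5-(TIPSO-methyl)-2H-pyran-3(6H)-one (C6 anomers) | O=C1C=C(CO[Si](C(C)C)(C(C)C)C(C)C)C(O)O[C@H]1c1ccc(O[Si](C)(C)C(C)(C)C)cc1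
A7 | alternative 3 | (S)-[4-(TIPSO-methyl)furan-2-yl][4-(TBSO)phenyl]methanol | O[C@H](c1cc(CO[Si](C(C)C)(C(C)C)C(C)C)co1)c1ccc(O[Si](C)(C)C(C)(C)C)cc1
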